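## The problem

Target 19 is a daucane-type diester. A cyclopentane (ring A: C1 with the angular methyl, C2 with the acetoxy group, C3, C4 with hydroxyl and isopropyl, C5) is trans-fused along C1–C5 to a cycloheptene (ring B: C5, C6 with the 4-hydroxybenzoyloxy group, C7, C8 with a methyl group, C9, C10, C1; double bond C8=C9). These locants are used for every intermediate below.

Five stereocentres (C1, C2, C4, C5, C6) lie on adjacent or 1,3-related carbons. On ring A the C4 hydroxyl, the C1 methyl and the C5–C6 bond share one face; isopropyl, C5–H, the C1–C10 bond and the acetoxy group share the other.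

C4 is a tertiary carbinol that no neighbouring centre can set, so it must be made enantioselectively or resolved. Every other centre can be relayed from it:
- its oxygen can deliver C6 to C5 on the same face;
- C5 then sends C10 to the opposite face of C1;
- the free C4 hydroxyl can steer hydride to C2 and a carbon nucleophile to C6.

The groups that limit the choice of reagents are:
- two different esters and a free phenol, which forbid strong base or nucleophilic hydride late in the route and require C2–O and C6–O to be told apart;
- the tertiary C4 alcohol, which is the aldol partner of any C2 ketone or C6 aldehyde intermediate and can cleave or dehydrate;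
- the trisubstituted alkene.

Ring B must be closed as a seven-membered ring in a setting where five-membered closures at C5 are geometrically possible.

The feature that opens the route is the substitution of ring A: oxygen on C2 and C4, a fully substituted C4 with isopropyl, and the methyl-bearing C1 between C2 and C5. This is 4-hydroxy-4-isopropyl-2-methylcyclopent-2-enone 5 (C2 carbonyl, C1=C5 alkene), which the 2-furylmethanol 4 should give by Piancatelli rearrangement.

## Retrosynthesis

**19 to 18.** Only the phenol O–H is exchanged for O–Si. The aryl silyl ether is the single protecting group of the route and falls to buffered fluoride, which neither ester notices.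

**18 to 17 (C8=C9).** The trisubstituted alkene is cut by ring-closing metathesis. It is the one bond of ring B that bears no stereocentre. The neighbouring cuts (C6–C7 by allylation or aldol, C7–C8 by enolate alkenylation) would need a polar seven-membered closure that a five-membered closure onto C5 can outrun. The precursor 17 is monocyclic, with an allyl group on C1 and a methallyl unit on C6. The forward step must join a 1,1-disubstituted and a monosubstituted alkene across a trans-disposed pair of chains.

**17 to 16 to 15 (C2–O).** The acetate is removed and C2 is returned to the ketone. Keeping C2 as the carbonyl that the key step produces avoids any protection of this position. The C2 carbinol is asked of a hydride delivered from the free C4 hydroxyl, which puts the new C–H on the hydroxyl face and the oxygen trans to it.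

**15 to 13 and 14 (C6–O acyl bond).** The aroyl group is cut off as acid 14. It is placed on C6 while C2 is still a ketone, so the two secondary hydroxyls never coexist and need no differentiation.

**13 to 11 and 12 (C6–C7).** The homoallylic carbinol is cut to aldehyde 11 and methallyl bromide 12. This cut is preferred over reduction of a ring B ketone at C6, whose facial outcome in a flexible hydroazulenone is hard to foresee. In 11 the C4 hydroxyl and the aldehyde oxygen can bind one metal, and the two faces of that chelate differ clearly (C1 on one, C5–H on the other). The forward reaction must be selective for the aldehyde over the C2 ketone and tolerate the free tertiary alcohol.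

**11 to 10 to 9 (oxidation level and C6–Si).** The aldehyde comes from primary alcohol 10, and 10 from Tamao oxidation of the cis-fused oxasilolane 9. C6 is thus carried as a silicon-bound methylene and both hydroxyls are released together.

**9 to 7 and 8 (C5–C6 and C1–C10).** Both bonds are cut in one radical sequence: the silicon-tethered CH2 radical of 7 adds to C5, and the resulting C1 radical takes an allyl group from stannane 8. An intermolecular organocopper addition to an O-protected form of 5 was weighed against this. There the usual preference for attack anti to an allylic oxygen and the bulk of isopropyl pull in opposite directions, so the C5 face is not predictable. The tether removes the question, because the five-membered oxasilolane can only be cis-fused. The radical path also never forms an enolate next to the β-silyloxy group, so elimination of the C4 oxygen is excluded. The forward step must cyclise faster than the first radical is trapped and must allylate C1 anti to the new C5–C6 bond.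

**7 to 5 and 6 (O–Si).** Silylation of the tertiary alcohol with chlorosilane 6 installs the C6 carbon.

**5 to 4 (C3–C4), the key disconnection.** Ring A is opened between C3 and C4 and recognised as the rearrangement product of furan 4. The furan oxygen is the C2 carbonyl oxygen, the furan methyl is the C1 methyl, and the isopropyl-bearing furan carbon is C4. A flat heteroarene replaces a ring with a tertiary stereocentre. The forward reaction must set C4 in the (R) configuration, which only a chiral acid can do.

**4 to 3 to 1 and 2.** The alcohol comes from ester 3 by reduction, and 3 from commercial furoate 1 and 2-chloropropane 2 by Friedel–Crafts alkylation at the free α-position.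

## Roads not taken

**Alternative 1:** The cut removes C7 from ring B (bonds C6–C7 and C7–C8), which turns the hydroazulene into a hydrindane.
- Forward step: the trimethylsilyl enol ether A2 is reached from the (R)-Hajos–Parrish ketone A3 by ketalisation, reduction to the trans ring fusion and silylation. It is cyclopropanated (CH2I2, Et2Zn) and opened with FeCl3 and then NaOAc to give cycloheptenone A1, a one-carbon ring expansion of the Saegusa type.
- Merits: C1 enters enantiopure from a proline-catalysed aldol reaction proven on scale, the trans fusion is fixed before the ring grows, and every operation up to A1 has direct precedent. In certainty of absolute configuration this road is better than the chosen one.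
- Weak points: ring A of A1 is oxidised at C2 only. C4 is a plain methylene group, and making it a carbinol that bears isopropyl would need an enone, an oxygen transposition and a face-selective carbonyl addition. Ring B still needs oxygen at C6, a methyl group at C8 and a regiodefined C8=C9 bond from a ketone that can enolise or dehydrate to either side.
- Comparison: well over twenty steps with two regiochemical gambles are estimated. The chosen plan sets against the secure start of alternative 1 a ring A that appears with all its substituents in one step. The price is an unproven asymmetric step whose fallback is a resolution.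

**Alternative 2:** C1 is cut from both C2 and C5, so ring A shrinks to a cyclobutanone and ring B opens to a chain ending in a tosylhydrazone (A5).
- Forward step: base converts the hydrazone carbon C1 of A5 into a diazo carbon, which is meant to add to the cyclobutanone carbonyl C2. Shift of C5 from C2 to C1 with loss of N2 would enlarge the four-membered ring to ring A and close ring B in the same event, giving A4.
- Merits: A4 already holds C1, C4, C5, C6 and the C8=C9 bond, so four or five functional-group steps would finish the synthesis. In the brevity of its end game it is better than the chosen route, which closes ring B separately.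
- Weak points: a non-stabilised secondary diazo carbon prefers 1,2-hydride shift or addition to the C8=C9 bond. The carbonyl addition must pass through an eight-membered transition ring. Migration of C3 in place of C5 and epoxide formation are open. The configuration of quaternary C1 rests on an approach geometry that cannot be predicted. A5 itself, a β-silyloxy cyclobutanone with three contiguous stereocentres, is prone to retro-aldol opening and long to make.
- Comparison: the chosen plan forms its C–C bonds in steps that each have a close analogue; only its enantiocontrol is untested.

**Alternative 3:** The cut runs across C5–C1 and C9–C10 and adds an oxygen bridge between C5 and C9. The precursor A7 is an acetoxypyranone joined through C4, C3 and C2 to an isopropenyl group.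
- Forward step: an amine base expels acetate, and the oxidopyrylium form of A7 adds to the alkene in an intramolecular (5+2) cycloaddition to give A6. This closes ring A and ring B and creates quaternary C1 at once.
- Merits: this cycloaddition is among the most dependable entries to a fused five–seven system with a three-atom tether. Its facial course is set by C2 and C4 already on the tether, and it also starts from a furan. In bonds formed per step and in precedent for the key step it is superior to the chosen plan.
- Weak points: C5 of A6 is a fully substituted bridgehead bound to oxygen where the target has hydrogen. The C5–O bond must be cleaved reductively (SmI2 next to the C6 ketone) with control of an epimerisable C5–H. The freed C9 hydroxyl must be removed, the alkene moved from C7=C8 to C8=C9, and the C6 ketone reduced selectively. The fully substituted C4 attached directly to the reacting pyrylium carbon is likely to slow the cycloaddition.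
- Comparison: six to eight corrective steps after the key step are estimated. The chosen plan reaches ring B by metathesis with every carbon already at its final oxidation level, but it has to accept a stepwise build-up and the open question of enantiocontrol.

Key step: step 3

Assumption: acid 14 and both antipodes of the chiral acid of step 3 are taken as purchasable; the catalyst antipode is chosen so that the (R)-enantiomer 5 results.

## Route

Step 1
Reactants: 1 methyl 3-methylfuran-2-carboxylate; 2 2-chloropropane
Product: 3 methyl 5-isopropyl-3-methylfuran-2-carboxylate
Conditions: AlCl3 (2 equiv), CS2, 0 °C to rt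
Reagents that add atoms: none
Why: Friedel–Crafts alkylation; furan-2-carboxylates are alkylated at the free α-position, and the ester deactivates the ring enough to stop after one isopropyl group has entered.

Step 2
Reactants: 3 methyl 5-isopropyl-3-methylfuran-2-carboxylate
Product: 4 (5-isopropyl-3-methylfuran-2-yl)methanol
Conditions: LiAlH4, Et2O, 0 °C; aqueous NaOH work-up
Reagents that add atoms: none
Why: Hydride reduction of the ester to the primary alcohol; the basic work-up protects the acid-sensitive furylmethanol.

Step 3
Reactants: 4 (5-isopropyl-3-methylfuran-2-yl)methanol
Product: 5 (R)-4-hydroxy-4-isopropyl-2-methylcyclopent-2-en-1-one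
Conditions: chiral N-triflylphosphoramide of 3,3'-bis(2,4,6-triisopropylphenyl)-BINOL (10 mol %), H2O (5 equiv), CHCl3 (0.05 M), 40 °C
Reagents that add atoms: water, O
Why: Proposed new method: the acid ionises the electron-rich furylmethanol to a furfuryl cation stabilised by the 3-methyl and 5-isopropyl groups, water adds at the isopropyl-bearing furan carbon, the hemiketal opens to a dihydroxypentadienyl cation, and thermal conrotatory 4π-electrocyclisation joins C3 to C4 before proton loss gives the enone, so that the furan oxygen ends as the C2 carbonyl and the water oxygen as the C4 hydroxyl. The closest known reactions are the racemic Piancatelli rearrangement of 5-alkyl-2-furylmethanols in hot aqueous acid, the chiral phosphoric acid-catalysed aza-Piancatelli rearrangement and the chiral Brønsted acid-catalysed Nazarov cyclisation, all of which pass through the same kind of cation. Ring A closes by this Nazarov-type conrotatory closure of a five-carbon cation, with one new C–C bond. The only stereocentre, C4, is fixed by the sense of conrotation: the CH2 terminus is unsubstituted and the isopropyl group should sit on the outside of the U-shaped cation, so the two senses give the two enantiomers, and the chiral phosphoramide anion, hydrogen-bonded to both hydroxyls of the cation, is the element that must bias it. The step needs hydration at the ring carbon (attack at the exocyclic carbon only returns 4) and suppression of furan oligomerisation, which the substrate helps by having only one unsubstituted and hindered ring position. Above all it needs torquoselectivity, which nothing in the substrate secures; a low water content in a non-polar solvent is meant to keep the ion pair tight.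

Step 4
Reactants: 5 (R)-4-hydroxy-4-isopropyl-2-methylcyclopent-2-en-1-one; 6 (bromomethyl)chlorodimethylsilane
Product: 7 (R)-4-{[(bromomethyl)dimethylsilyl]oxy}-4-isopropyl-2-methylcyclopent-2-en-1-one
Conditions: Et3N, DMAP (cat.), CH2Cl2, 0 °C to rt
Reagents that add atoms: none
Why: DMAP-catalysed silylation of the tertiary allylic alcohol with a small chlorosilane installs the Nishiyama–Stork temporary silicon tether; no stereocentre is touched.

Step 5
Reactants: 7 (R)-4-{[(bromomethyl)dimethylsilyl]oxy}-4-isopropyl-2-methylcyclopent-2-en-1-one; 8 allyltributylstannane
Product: 9 (3aR,4R,6aR)-4-allyl-6a-isopropyl-2,2,4-trimethylhexahydro-5H-cyclopenta[d][1,2]oxasilol-5-one (cis-fused oxasilolane; allyl on C1 trans to the C5–C6 bond)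
Conditions: 8 (5 equiv), AIBN (0.2 equiv, in portions), PhH (0.05 M), 80 °C
Reagents that add atoms: none
Why: Tin-mediated radical chain: bromine abstraction, 5-exo-trig addition of the nucleophilic α-silyl radical to the enone β-carbon C5 (Nishiyama–Stork cyclisation, necessarily cis to the C4–O bond), then Keck allylation of the tertiary α-keto radical at C1. The stannane approaches the convex face anti to the new C5–C6 bond, so C5 and C1 are both set as in the target.

Step 6
Reactants: 9 cis-fused oxasilolane ketone
Product: 10 (2R,3S,4R)-2-allyl-4-hydroxy-3-(hydroxymethyl)-4-isopropyl-2-methylcyclopentan-1-one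
Conditions: H2O2 (30 % aq), KF, KHCO3, THF/MeOH, rt
Reagents that add atoms: hydrogen peroxide, OO
Why: Tamao oxidation of the alkoxysilane C–Si bond frees the C6 primary and C4 tertiary hydroxyls; the weakly basic peroxide medium leaves the hindered ketone and the terminal alkene alone.

Step 7
Reactants: 10 (2R,3S,4R)-2-allyl-4-hydroxy-3-(hydroxymethyl)-4-isopropyl-2-methylcyclopentan-1-one
Product: 11 (1R,2R,5R)-2-allyl-5-hydroxy-5-isopropyl-2-methyl-3-oxocyclopentane-1-carbaldehyde
Conditions: TEMPO (10 mol %), PhI(OAc)2 (1.1 equiv), CH2Cl2, rt
Reagents that add atoms: none
Why: Oxoammonium oxidation is selective for the primary alcohol and stops at the aldehyde. C5 is not at risk, because the arrangement cis to the C4 hydroxyl and the C1 methyl is also the more stable epimer.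

Step 8
Reactants: 11 C6 aldehyde; 12 3-bromo-2-methylprop-1-ene
Product: 13 (2R,3S,4R)-2-allyl-4-hydroxy-3-[(1S)-1-hydroxy-3-methylbut-3-en-1-yl]-4-isopropyl-2-methylcyclopentan-1-one
Conditions: In powder (2 equiv), 12 (3 equiv), THF/H2O (1:1), rt
Reagents that add atoms: none
Why: Indium-mediated Barbier allylation in water attacks the aldehyde and not the hindered ketone and tolerates the free alcohol. Chelation of the metal between the C4 hydroxyl and the aldehyde oxygen, as established for β-hydroxy aldehydes, exposes the face turned away from C1, which gives the (6S)-carbinol.

Step 9
Reactants: 13 diol ketone; 14 4-[(tert-butyldimethylsilyl)oxy]benzoic acid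
Product: 15 (1S)-1-[(1S,2R,5R)-2-allyl-5-hydroxy-5-isopropyl-2-methyl-3-oxocyclopentyl]-3-methylbut-3-en-1-yl 4-[(tert-butyldimethylsilyl)oxy]benzoate
Conditions: EDC·HCl, DMAP, CH2Cl2, rt
Reagents that add atoms: none
Why: Steglich esterification acylates the secondary C6 hydroxyl; the tertiary C4 hydroxyl, flanked by isopropyl, does not react.

Step 10
Reactants: 15 C6 ester with C2 ketone
Product: 16 (1S)-1-[(1S,2R,3S,5R)-2-allyl-3,5-dihydroxy-5-isopropyl-2-methylcyclopentyl]-3-methylbut-3-en-1-yl 4-[(tert-butyldimethylsilyl)oxy]benzoate
Conditions: Me4NBH(OAc)3, MeCN/AcOH (1:1), −20 °C to 0 °C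
Reagents that add atoms: none
Why: Evans–Saksena reduction: the C4 hydroxyl exchanges onto boron and delivers hydride within the complex to the same face of the C2 ketone, which gives the C2 alcohol trans to the C4 hydroxyl; the reagent does not reduce esters or ketones that lack a directing group.

Step 11
Reactants: 16 C2 alcohol
Product: 17 (1S)-1-[(1S,2R,3S,5R)-3-acetoxy-2-allyl-5-hydroxy-5-isopropyl-2-methylcyclopentyl]-3-methylbut-3-en-1-yl 4-[(tert-butyldimethylsilyl)oxy]benzoate
Conditions: Ac2O, pyridine, DMAP (cat.), CH2Cl2, 0 °C to rt
Reagents that add atoms: acetic anhydride, CC(=O)OC(C)=O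
Why: DMAP-catalysed acetylation of the only secondary hydroxyl; the hindered tertiary C4 hydroxyl stays free.

Step 12
Reactants: 17 diene
Product: 18 (1S,3R,3aS,4S,8aR)-1-acetoxy-3-hydroxy-3-isopropyl-6,8a-dimethyl-1,2,3,3a,4,5,8,8a-octahydroazulen-4-yl 4-[(tert-butyldimethylsilyl)oxy]benzoate
Conditions: second-generation Grubbs catalyst RuCl2(=CHPh)(PCy3)(H2IMes) (5 mol %), CH2Cl2 (0.005 M), 40 °C
Reagents that add atoms: none
Why: Ring-closing metathesis of the allyl and methallyl termini closes the trans-fused seven-membered ring B and forms the trisubstituted C8=C9 bond; quaternary C1 and the ring A scaffold hold the two chains close.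

Step 13
Reactants: 18 silyl-protected target
Product: 19 (1S,3R,3aS,4S,8aR)-1-acetoxy-3-hydroxy-3-isopropyl-6,8a-dimethyl-1,2,3,3a,4,5,8,8a-octahydroazulen-4-yl 4-hydroxybenzoate (CNP0275279.1)
Conditions: TBAF, AcOH (1:1), THF, 0 °C
Reagents that add atoms: none
Why: Fluoride cleaves the aryl silyl ether; buffering with acetic acid keeps the phenoxide from attacking or migrating either ester.

## Compound list

1 | methyl 3-methylfuran-2-carboxylate | COC(=O)c1occc1C | starting material
2 | 2-chloropropane | CC(C)Cl | starting material
3 | methyl 5-isopropyl-3-methylfuran-2-carboxylate | COC(=O)c1oc(C(C)C)cc1C | intermediate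
4 | (5-isopropyl-3-methylfuran-2-yl)methanol | OCc1oc(C(C)C)cc1C | intermediate
5 | (R)-4-hydroxy-4-isopropyl-2-methylcyclopent-2-en-1-one | O=C1C[C@@](O)(C(C)C)C=C1C | intermediate
6 | (bromomethyl)chlorodimethylsilane | C[Si](C)(Cl)CBr | starting material
7 | (R)-4-{[(bromomethyl)dimethylsilyl]oxy}-4-isopropyl-2-methylcyclopent-2-en-1-one | O=C1C[C@@](O[Si](C)(C)CBr)(C(C)C)C=C1C | intermediate
8 | allyltributylstannane | C=CC[Sn](CCCC)(CCCC)CCCC | starting material
9 | (3aR,4R,6aR)-4-allyl-6a-isopropyl-2,2,4-trimethylhexahydro-5H-cyclopenta[d][1,2]oxasilol-5-one | O=C1C[C@]2(C(C)C)O[Si](C)(C)C[C@@H]2[C@@]1(C)CC=C | intermediate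
10 | (2R,3S,4R)-2-allyl-4-hydroxy-3-(hydroxymethyl)-4-isopropyl-2-methylcyclopentan-1-one | O=C1C[C@@](O)(C(C)C)[C@H](CO)[C@@]1(C)CC=C | intermediate
11 | (1R,2R,5R)-2-allyl-5-hydroxy-5-isopropyl-2-methyl-3-oxocyclopentane-1-carbaldehyde | O=C1C[C@@](O)(C(C)C)[C@H](C=O)[C@@]1(C)CC=C | intermediate
12 | 3-bromo-2-methylprop-1-ene | C=C(C)CBr | starting material
13 | (2R,3S,4R)-2-allyl-4-hydroxy-3-[(1S)-1-hydroxy-3-methylbut-3-en-1-yl]-4-isopropyl-2-methylcyclopentan-1-one | O=C1C[C@@](O)(C(C)C)[C@H]([C@@H](O)CC(C)=C)[C@@]1(C)CC=C | intermediate
14 | 4-[(tert-butyldimethylsilyl)oxy]benzoic acid | CC(C)(C)[Si](C)(C)Oc1ccc(cc1)C(=O)O | starting material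
15 | (1S)-1-[(1S,2R,5R)-2-allyl-5-hydroxy-5-isopropyl-2-methyl-3-oxocyclopentyl]-3-methylbut-3-en-1-yl 4-[(tert-butyldimethylsilyl)oxy]benzoate | O=C1C[C@@](O)(C(C)C)[C@H]([C@@H](OC(=O)c2ccc(O[Si](C)(C)C(C)(C)C)cc2)CC(C)=C)[C@@]1(C)CC=C | intermediate
16 | (1S)-1-[(1S,2R,3S,5R)-2-allyl-3,5-dihydroxy-5-isopropyl-2-methylcyclopentyl]-3-methylbut-3-en-1-yl 4-[(tert-butyldimethylsilyl)oxy]benzoate | O[C@H]1C[C@@](O)(C(C)C)[C@H]([C@@H](OC(=O)c2ccc(O[Si](C)(C)C(C)(C)C)cc2)CC(C)=C)[C@@]1(C)CC=C | intermediate
17 | (1S)-1-[(1S,2R,3S,5R)-3-acetoxy-2-allyl-5-hydroxy-5-isopropyl-2-methylcyclopentyl]-3-methylbut-3-en-1-yl 4-[(tert-butyldimethylsilyl)oxy]benzoate | CC(=O)O[C@H]1C[C@@](O)(C(C)C)[C@H]([C@@H](OC(=O)c2ccc(O[Si](C)(C)C(C)(C)C)cc2)CC(C)=C)[C@@]1(C)CC=C | intermediate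
18 | (1S,3R,3aS,4S,8aR)-1-acetoxy-3-hydroxy-3-isopropyl-6,8a-dimethyl-1,2,3,3a,4,5,8,8a-octahydroazulen-4-yl 4-[(tert-butyldimethylsilyl)oxy]benzoate | CC(=O)O[C@H]1C[C@@](O)(C(C)C)[C@@H]2[C@@H](OC(=O)c3ccc(O[Si](C)(C)C(C)(C)C)cc3)CC(C)=CC[C@@]12C | intermediate
19 | (1S,3R,3aS,4S,8aR)-1-acetoxy-3-hydroxy-3-isopropyl-6,8a-dimethyl-1,2,3,3a,4,5,8,8a-octahydroazulen-4-yl 4-hydroxybenzoate | CC(=O)O[C@H]1C[C@@](O)(C(C)C)[C@@H]2[C@@H](OC(=O)c3ccc(O)cc3)CC(C)=CC[C@@]12C | target

## Step count and least certain steps

Total steps: 13. Longest linear sequence: 13 steps (1 to 19).

**Step 3 (key step, proposed new method).**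
- Most likely failure: low enantioselectivity. Closure through a loosely paired or water-solvated cation, or through an acid-free thermal pathway, is not under the influence of the chiral anion, and a cation with the hydroxyl on the outside would give the opposite enantiomer for the same sense of rotation. Oligomerisation of the furfuryl cation or hydrolytic ring opening would lower the yield.
- Fallback: it sets out from 4 and uses the known racemic rearrangement (ZnCl2, 1,4-dioxane/H2O, reflux) to give racemic 4-hydroxy-4-isopropyl-2-methylcyclopent-2-en-1-one F1. The enantiomers are separated by preparative chromatography on a polysaccharide-carbamate chiral stationary phase, and the (R)-enantiomer is 5, where the route is rejoined. A partly enriched product of the catalytic reaction can be upgraded in the same way.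

**Step 5.**
- Most likely failure: trapping of the first α-silyl radical by the stannane before it cyclises, or failure of the hindered tertiary C1 radical to capture the allyl group, so that reduction or oligomerisation takes over. Incomplete facial selectivity at C1 is a lesser risk, since the convex face and the 1,2-trans preference point the same way.
- Fallback: it sets out from 7 and separates the two bond formations. Reductive Nishiyama–Stork cyclisation with Bu3SnH and AIBN gives the C1–H ketone (3aR,6aR)-6a-isopropyl-2,2,4-trimethylhexahydro-5H-cyclopenta[d][1,2]oxasilol-5-one F2 as a mixture of C1 epimers. TMSOTf and Et3N convert it to the more substituted trimethylsilyl enol ether (3aR,6aR)-6a-isopropyl-2,2,4-trimethyl-5-[(trimethylsilyl)oxy]-3,3a,6,6a-tetrahydro-2H-cyclopenta[d][1,2]oxasilole F3. Tsuji allylation with allyl methyl carbonate under Pd2(dba)3 and dppe alkylates C1 without base on the face anti to the C5–C6 bond and comes back to the route at 9.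

**Step 8.**
- Most likely failure: poor facial selectivity at C6 if the tertiary hydroxyl binds the metal too weakly in water for the chelate to dominate, so that the conformer with the aldehyde oxygen turned toward C1 reacts as well. Retro-aldol cleavage or dehydration of the β-hydroxy aldehyde is a second risk.
- Fallback: it sets out from 11 and replaces substrate control by reagent control. Brown methallylboration with the antipode of B-methallyldiisopinocampheylborane that is matched to the (6S)-carbinol, at −78 °C with oxidative work-up, returns to the route at 13. This fallback makes no compound outside the list (F0).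

**Step 1.**
- Most likely failure: loss of regiocontrol (alkylation at the β-position next to the methyl group, or a second alkylation) and acid-induced resinification of the furan.
- Fallback: it sets out from 1. Bromination at the free α-position (NBS, DMF) gives methyl 5-bromo-3-methylfuran-2-carboxylate F4. Negishi coupling with isopropylzinc bromide iPrZnBr under Pd(OAc)2 and CPhos then fixes the isopropyl group at that carbon and returns to the route at 3.

## Further compounds

F1 | step 3 | racemic 4-hydroxy-4-isopropyl-2-methylcyclopent-2-en-1-one | CC1=CC(O)(C(C)C)CC1=O
F2 | step 5 | (3aR,6aR)-6a-isopropyl-2,2,4-trimethylhexahydro-5H-cyclopenta[d][1,2]oxasilol-5-one (C1–H ketone, both C1 epimers) | O=C1C[C@]2(C(C)C)O[Si](C)(C)C[C@@H]2C1C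
F3 | step 5 | (3aR,6aR)-6a-isopropyl-2,2,4-trimethyl-5-[(trimethylsilyl)oxy]-3,3a,6,6a-tetrahydro-2H-cyclopenta[d][1,2]oxasilole | CC1=C(O[Si](C)(C)C)C[C@]2(C(C)C)O[Si](C)(C)C[C@H]12
F0 | step 8 | none | none
F4 | step 1 | methyl 5-bromo-3-methylfuran-2-carboxylate | COC(=O)c1oc(Br)cc1C
A1 | alternative 1 | trans-fused hydroazulenone with C8 ketone, C6=C7 alkene and C2 ethylene ketal | C[C@@]12CCC(=O)C=C[C@H]1CCC23OCCO3
A2 | alternative 1 | trimethylsilyl enol ether (C6=C8) of the trans-hydrindanone C2 ethylene ketal | C[C@@]12CCC(O[Si](C)(C)C)=C[C@H]1CCC23OCCO3
A3 | alternative 1 | (R)-Hajos–Parrish ketone, (7aR)-7a-methyl-2,3,7,7a-tetrahydro-1H-indene-1,5(6H)-dione | C[C@@]12CCC(=O)C=C1CCC2=O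
A4 | alternative 2 | trans-fused hydroazulen-2-one with C4 triethylsilyl ether, C6 tert-butyldimethylsilyl ether and C8=C9 alkene | O=C1C[C@@](O[Si](CC)(CC)CC)(C(C)C)[C@@H]2[C@@H](O[Si](C)(C)C(C)(C)C)CC(C)=CC[C@@]12C
A5 | alternative 2 | cyclobutanone (C2–C5) carrying the C6–C10 chain that ends in the tosylhydrazone of the C1 methyl ketone | O=C1C[C@@](O[Si](CC)(CC)CC)(C(C)C)[C@@H]1[C@@H](O[Si](C)(C)C(C)(C)C)C/C(C)=C\CC(C)=NNS(=O)(=O)c1ccc(C)cc1
A6 | alternative 3 | oxygen-bridged (C5–O–C9) hydroazulenone with C6 ketone, C7=C8 alkene, C2 tert-butyldimethylsilyl ether and C4 triethylsilyl ether | CC(C)(C)[Si](C)(C)O[C@H]1C[C@@](O[Si](CC)(CC)CC)(C(C)C)[C@]2(O3)C(=O)C=C(C)[C@@H]3C[C@@]12C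
A7 | alternative 3 | 6-acetoxy-5-methyl-2H-pyran-3(6H)-one carrying at its 2-position the C4–C1 chain with the isopropenyl group | CC(=O)OC1OC(C(=O)C=C1C)[C@](O[Si](CC)(CC)CC)(C(C)C)C[C@H](O[Si](C)(C)C(C)(C)C)C(C)=C
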